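**Plan**
Labels: ring A is the monohydroxy ring (C1 OH, C3 ether O, C5 CH2). Ring B is the hydroquinone ring (C1 ether O, C2 OH, C3 CH2, C5 OH). The target has no stereocentre and no alkene, so no stereochemistry has to be set.
Cuts: first the three O–H groups go back to O–CH3. Then ring A C5–CH2 (which opens the 21-membered ring) and ring B C3–CH2 are cut in the same operation, releasing the whole bridge as tetradeca-1,13-diene. Last comes the ether bond O–C1 of ring B.
Forward: 4-methoxyphenol gives a symmetric ring B dibromide, and an Ullmann coupling joins ring A to ring B. In one flask the C14 chain is then joined to ring B at C–Br and closes the macrocycle at the C–Cl of ring A. Global demethylation finishes the route.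
Enabling feature: the bridge is an unbranched (CH2)14 ending in two ArC–CH2 bonds of the same kind, so it equals a doubly hydroborated α,ω-diene. Ring A C5 is meta to both O1 and O3, out of reach of electrophilic alkylation but open to ipso coupling of a chloride bought with the phenol. The C–O–C hinge between two 1,3-bridged arenes leaves the 21-membered ring unstrained.

Key step: step 4

Step 1
Reactants: 1 4-methoxyphenol
Product: 2 2,6-dibromo-4-methoxyphenol
Conditions: Br2 (2.1 equiv), CH2Cl2, 0 °C to rt
Reagents that add atoms: bromine, BrBr
Why: Electrophilic aromatic bromination, in which the free OH outranks OMe as director and its para position is blocked, so both bromines should enter ortho to OH.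

Step 2
Reactants: 2 2,6-dibromo-4-methoxyphenol
Product: 3 1,3-dibromo-2,5-dimethoxybenzene
Conditions: MeI, K2CO3, acetone, reflux
Reagents that add atoms: iodomethane, CI
Why: Williamson O-methylation of an acidic, doubly ortho-brominated phenol with a small electrophile, giving a symmetric dibromide with two equivalent C–Br bonds.

Step 3
Reactants: 3 1,3-dibromo-2,5-dimethoxybenzene (threefold excess, surplus recovered), 4 3-chloro-5-methoxyphenol
Product: 5 1-bromo-3-(3-chloro-5-methoxyphenoxy)-2,5-dimethoxybenzene
Conditions: CuI (10 mol %), picolinic acid (20 mol %), K3PO4, DMSO, 100 °C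
Reagents that add atoms: none
Why: Ligand-accelerated Ullmann diaryl ether coupling, in which the two C–Br bonds of 3 are equivalent so only one mono-ether can form, the excess of 3 should hold the reaction at the first substitution, and the C–Cl bond of 4 is inert to monovalent copper at this temperature.

Step 4
Reactants: 5 1-bromo-3-(3-chloro-5-methoxyphenoxy)-2,5-dimethoxybenzene, 6 tetradeca-1,13-diene
Product: 9 tri-O-methyl ether of the target (21-membered ring built from the (CH2)14 bridge; C3–C2–C1 of the 2,5-dimethoxy ring B; the ether O; C3–C4–C5 of the 1-methoxy ring A), via 1,14-bis(9-BBN)tetradecane 7 (not isolated), via ring-B-coupled chloroaryl borane 8 (not isolated)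
Conditions: 6 (1.5 equiv), 9-BBN-H (3.1 equiv), THF, 0 °C to rt; diluted with THF–H2O, Pd(OAc)2 (10 mol %), SPhos (20 mol %), K3PO4 (6 equiv), 65 °C; 5 added by syringe pump over 20 h, final 1 mM
Reagents that add atoms: none
Why: Mechanism: 9-BBN-H adds anti-Markovnikov to both vinyl groups of 6 to give 7; zerovalent palladium inserts into the C–Br bond at C3 of ring B of 5, the hydroxyborate of 7 transmetalates and reductive elimination gives 8, whose chain still ends in a 9-BBN group; the same SPhos-ligated catalyst then inserts into the C–Cl bond at C5 of ring A, the pendant borate transmetalates within the molecule and C(sp2)–C(sp3) reductive elimination forms the ring A C5–CH2 bond. The closest known reaction type is the double B-alkyl Suzuki–Miyaura coupling of dihaloarenes with bis(9-BBN) adducts of α,ω-dienes to cyclophanes, next to the many hydroboration/B-alkyl Suzuki–Miyaura macrocyclisations. The one ring closed is the 21-membered ring (14 CH2, three atoms of each arene, the ether O), in an end-to-end closure through a 22-membered palladacycle that should be free of transannular strain. No stereocentre or alkene geometry arises. The order of the two couplings (ring B first, ring closure at ring A) is secured by the large rate gap between C–Br and C–Cl in oxidative addition, and the site on ring A, meta to both oxygens and closed to electrophilic alkylation, is secured by ipso replacement of the chloride that 4 brought in. Ring closure over oligomerisation is secured by feeding 5 slowly into a dilute pool of 7, so that each molecule of 8 meets its own borane end at an effective molarity above the millimolar concentration of foreign borane and halide.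

Step 5
Reactants: 9 tri-O-methyl ether of the target
Product: 10 target CNP0393720.0 (ring A: 1-OH, 3-O-aryl, 5-CH2; ring B: 1-O-aryl, 2-OH, 3-CH2, 5-OH; (CH2)14 bridge)
Conditions: BBr3 (6 equiv), CH2Cl2, −78 °C to rt; then H2O, under argon
Reagents that add atoms: none
Why: Lewis acid ether cleavage with BBr3 (O–B complexation, then SN2 attack of bromide on methyl) should remove all three methyl groups, while the diaryl ether, which offers no sp3 carbon to bromide, and the saturated bridge stay intact.

**Compound list**
1 | 4-methoxyphenol | COc1ccc(O)cc1 | starting material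
2 | 2,6-dibromo-4-methoxyphenol | COc1cc(Br)c(O)c(Br)c1 | intermediate
3 | 1,3-dibromo-2,5-dimethoxybenzene | COc1cc(Br)c(OC)c(Br)c1 | intermediate
4 | 3-chloro-5-methoxyphenol | COc1cc(O)cc(Cl)c1 | starting material
5 | 1-bromo-3-(3-chloro-5-methoxyphenoxy)-2,5-dimethoxybenzene | COc1cc(Br)c(OC)c(Oc2cc(Cl)cc(OC)c2)c1 | intermediate
6 | tetradeca-1,13-diene | C=CCCCCCCCCCCCC=C | starting material
7 | 1,14-bis(9-borabicyclo[3.3.1]nonan-9-yl)tetradecane | B1(C2CCCC1CCC2)CCCCCCCCCCCCCCB1C2CCCC1CCC2 | intermediate
8 | 9-{14-[3-(3-chloro-5-methoxyphenoxy)-2,5-dimethoxyphenyl]tetradecyl}-9-borabicyclo[3.3.1]nonane | COc1cc(CCCCCCCCCCCCCCB2C3CCCC2CCC3)c(OC)c(Oc2cc(Cl)cc(OC)c2)c1 | intermediate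
9 | tri-O-methyl ether of the target (21-membered diaryl ether cyclophane) | COc1cc2cc(c1)Oc1cc(OC)cc(c1OC)CCCCCCCCCCCCCC2 | intermediate
10 | CNP0393720.0 | Oc1cc2cc(c1)Oc1cc(O)cc(c1O)CCCCCCCCCCCCCC2 | target

Total step count: 5. Longest linear sequence: 5 steps (1 to 10).

**Steps most likely to fail**

Step 4. Intermolecular coupling of the chain-end borane (oligomerisation) and reductive loss of the chloride may outrun the slow oxidative addition at ring A.
The fallback moves the ring closure to the middle of the bridge and sets out from 5. Octa-1,7-diene in excess is mono-hydroborated with 9-BBN-H to 9-(oct-7-en-1-yl)-9-borabicyclo[3.3.1]nonane F1. An excess of this borane is coupled at both halides of 5 at ordinary concentration (Pd(OAc)2, SPhos, K3PO4, THF–H2O, 65 °C) to give 2,5-dimethoxy-1-[3-methoxy-5-(oct-7-en-1-yl)phenoxy]-3-(oct-7-en-1-yl)benzene F2. Ring-closing metathesis (second-generation Grubbs catalyst, CH2Cl2, reflux, 1 mM) should give the 21-membered cycloalkene F3 as an E/Z mixture. Hydrogenation (H2, Pd/C, EtOAc) merges both isomers and comes back to the route at 9.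

Step 3. Substitution at the hindered, electron-rich C–Br bond may be slow, and a second substitution at the remaining bromide or reductive debromination may compete.
The fallback reverses the polarity of the C–O coupling and sets out from 3. Single bromine–lithium exchange (n-BuLi, 1.0 equiv, THF, −78 °C) gives (3-bromo-2,5-dimethoxyphenyl)lithium F4. Trapping with B(OMe)3 gives dimethyl (3-bromo-2,5-dimethoxyphenyl)boronate F5, and oxidation in the same flask (H2O2, aq NaOH, 0 °C) gives 3-bromo-2,5-dimethoxyphenol F6. A Chan–Lam coupling of this phenol with commercial (3-chloro-5-methoxyphenyl)boronic acid (Cu(OAc)2, pyridine, 4 Å molecular sieves, CH2Cl2, air, rt) leaves both halides untouched and comes back to the route at 5.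

Step 5. Ether cleavage may stay incomplete, and ring B may be air-oxidised during the acidic work-up.
The fallback unmasks ring B oxidatively and sets out from 9. Oxidative demethylation of the 1,4-dimethoxyarene ((NH4)2Ce(NO3)6, MeCN–H2O, 0 °C) should give the stable, purifiable ring B 1,4-benzoquinone F7, with ring A untouched. Reduction (Na2S2O4, THF–H2O) gives the ring A mono-methyl ether of the target F8. A short treatment with BBr3 (CH2Cl2, 0 °C) then has only one unhindered methyl ether to cleave and comes back to the route at 10.

**Further compounds**
F1 | step 4 | 9-(oct-7-en-1-yl)-9-borabicyclo[3.3.1]nonane | C=CCCCCCCB1C2CCCC1CCC2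
F2 | step 4 | 2,5-dimethoxy-1-[3-methoxy-5-(oct-7-en-1-yl)phenoxy]-3-(oct-7-en-1-yl)benzene | COc1cc(CCCCCCC=C)c(OC)c(Oc2cc(CCCCCCC=C)cc(OC)c2)c1
F3 | step 4 | 21-membered cycloalkene, 7,8-didehydro bridge analogue of 9 (E/Z mixture) | COc1cc2cc(c1)Oc1cc(OC)cc(c1OC)CCCCCCC=CCCCCCC2
F4 | step 3 | (3-bromo-2,5-dimethoxyphenyl)lithium | [Li]c1cc(OC)cc(Br)c1OC
F5 | step 3 | dimethyl (3-bromo-2,5-dimethoxyphenyl)boronate | COB(OC)c1cc(OC)cc(Br)c1OC
F6 | step 3 | 3-bromo-2,5-dimethoxyphenol | COc1cc(O)c(OC)c(Br)c1
F7 | step 5 | macrocyclic ring B 1,4-benzoquinone with ring A methyl ether | COc1cc2cc(c1)OC1=CC(=O)C=C(C1=O)CCCCCCCCCCCCCC2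
F8 | step 5 | ring A mono-methyl ether of the target | COc1cc2cc(c1)Oc1cc(O)cc(c1O)CCCCCCCCCCCCCC2
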